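## Retrosynthetic overview

1. The target is traced back to a 3,19-diol methyl ester by late ring A adjustment: C3 is inverted through the 3-ketone, C19 goes from CH2OH to CHO, C3 is acetylated and the ester is hydrolysed.
2. The Δ7 alkene comes from the exocyclic Δ8(17) alkene by isomerisation.
3. Key disconnection C12–C13: a C12 aldehyde, used through its N–H hydrazone as an alkyl carbanion equivalent (a carbonyl carbon with reversed polarity), is joined under nickel catalysis to the normally electrophilic β-carbon of an (E)-β-tosyloxy crotonate. N2 is lost and the (13E) geometry is taken over from the enol tosylate.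
4. The C12 aldehyde comes from andrographolide by cleavage of the C12=C13 alkylidene-lactone bond; the enol tosylate comes from methyl acetoacetate.
5. No ring is formed: rings A and B, with C4, C5, C9 and C10 in the required ent-labdane configuration, are taken intact from andrographolide.

Assumption: natural (−)-andrographolide (bulk commercial ent-labdane) is accepted as a cheap starting material; labdane numbering is used, with C19 the axial C4 substituent cis to C20.

## Route

Step 1
Reactants: 1 methyl acetoacetate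
Product: 2 methyl (2E)-3-(p-toluenesulfonyloxy)but-2-enoate
Conditions: TsCl (1.5 equiv), N-methylimidazole (1.5 equiv), Et3N (1.5 equiv), MeCN, 0 °C to rt
Reagents that add atoms: p-toluenesulfonyl chloride, Cc1ccc(cc1)S(=O)(=O)Cl
Why: Stereoselective enol tosylation of a β-keto ester under amine (non-chelating) conditions puts OTs trans to CO2Me, giving the (E)-enol tosylate whose geometry later becomes the (13E) alkene.

Step 2
Reactants: 3 andrographolide
Product: 4 (3R,4R,5S,9R,10S)-3,19-dihydroxy-13,14,15,16-tetranorlabd-8(17)-en-12-al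
Conditions: KMnO4 (1.4 equiv), THF/H2O (20:1), −10 to 0 °C, 30 min, filtered through Celite
Reagents that add atoms: KMnO4 (potassium permanganate), [K+].[O-][Mn](=O)(=O)=O
Why: Oxidative alkene cleavage with permanganate (cyclic manganate ester, then C–C scission) should be fastest at the conjugated, sterically exposed C12=C13 alkylidene-lactone bond and spare the hindered 1,1-disubstituted Δ8(17) alkene and the alcohols in cold THF, so C12 is released as the aldehyde with no decalin stereocentre touched.

Step 3
Reactants: 4 (3R,4R,5S,9R,10S)-3,19-dihydroxy-13,14,15,16-tetranorlabd-8(17)-en-12-al; 5 hydrazine monohydrate; 2 methyl (2E)-3-(p-toluenesulfonyloxy)but-2-enoate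
Product: 7 methyl (3R,4R,5S,9R,10S,13E)-3,19-dihydroxylabda-8(17),13-dien-15-oate, via C12 NH2-hydrazone 6 (not isolated)
Conditions: N2H4·H2O (1.2 equiv), THF, rt, 1 h, volatiles removed; then 2 (1.3 equiv), Ni(cod)2 (10 mol %), PMe3 (20 mol %), K3PO4 (2 equiv), THF, 60 °C
Reagents that add atoms: none
Why: Proposed new method: the N–H hydrazone of 4 acts as an alkyl carbanion equivalent at C12 (carbonyl umpolung), zerovalent nickel inserts with retention into the ester-activated vinyl C–OTs bond of 2, the deprotonated hydrazone binds nickel and loses N2 (Wolff–Kishner-type denitrogenation on the metal) to give an alkyl(alkenyl)nickel species that reductively eliminates to the (13E)-enoate while the free diol and all stereocentres are untouched; the closest known reaction type is the nickel-catalysed cross-coupling of aldehyde N–H hydrazones with aryl halides and aryl sulfonates.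

Step 4
Reactants: 7 methyl (3R,4R,5S,9R,10S,13E)-3,19-dihydroxylabda-8(17),13-dien-15-oate
Product: 8 methyl (3R,4R,5S,9R,10S,13E)-3,19-dihydroxylabda-7,13-dien-15-oate
Conditions: Co(salen)Cl (5 mol %; salen = N,N′-bis(3,5-di-tert-butylsalicylidene)-1,2-cyclohexanediaminate), PhSiH3 (5 mol %), benzene, rt
Reagents that add atoms: none
Why: Radical hydrogen-atom-transfer alkene isomerisation (cobalt hydride gives H to C17, the C8 radical returns H from the accessible C7 methylene rather than the hindered C9–H) moves only the 1,1-disubstituted alkene to the trisubstituted Δ7 position, the electron-poor enoate being inert and no stereocentre involved.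

Step 5
Reactants: 8 methyl (3R,4R,5S,9R,10S,13E)-3,19-dihydroxylabda-7,13-dien-15-oate
Product: 9 methyl (4R,5S,9R,10S,13E)-3,19-dioxolabda-7,13-dien-15-oate
Conditions: Dess–Martin periodinane (2.6 equiv), CH2Cl2, 0 °C to rt, used crude
Reagents that add atoms: none
Why: Dess–Martin oxidation converts both alcohols under non-basic conditions into the β-keto aldehyde, which cannot enolise at the quaternary C4 (no epimerisation or elimination), and this erases the C3 configuration so that it can be reset.

Step 6
Reactants: 9 methyl (4R,5S,9R,10S,13E)-3,19-dioxolabda-7,13-dien-15-oate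
Product: 11 (3S,4R,5S,9R,10S,13E)-3,19-dihydroxylabda-7,13-dien-15-oic acid, via methyl ester diol 10 (not isolated)
Conditions: LiBH(s-Bu)3 (L-Selectride, 3 equiv), THF, −78 to 0 °C; then LiOH·H2O (10 equiv), MeOH/H2O, 40 °C; 1 M HCl to pH 3
Reagents that add atoms: lithium hydroxide, [Li+].[OH-]
Why: The bulky trialkylborohydride reduces the aldehyde and then attacks the C3 ketone along the equatorial trajectory (steric approach control, as for 4,4-disubstituted 3-keto terpenoids) to give the axial (3S) alcohol, the β,β-disubstituted enoate is not reduced at low temperature, and the methyl ester is then saponified in the same flask.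

Step 7
Reactants: 11 (3S,4R,5S,9R,10S,13E)-3,19-dihydroxylabda-7,13-dien-15-oic acid
Product: 12 (3S,4S,5S,9R,10S,13E)-3-hydroxy-19-oxolabda-7,13-dien-15-oic acid
Conditions: TEMPO (20 mol %), PhI(OAc)2 (1.3 equiv), dry CH2Cl2, rt
Reagents that add atoms: none
Why: Oxoammonium-mediated (TEMPO/PhI(OAc)2) oxidation is selective for the primary C19 alcohol over the hindered axial C3 alcohol and stops at the aldehyde without water, and the β-hydroxy aldehyde cannot dehydrate because C4 is quaternary.

Step 8
Reactants: 12 (3S,4S,5S,9R,10S,13E)-3-hydroxy-19-oxolabda-7,13-dien-15-oic acid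
Product: 14 (3S,4S,5S,9R,10S,13E)-3-acetoxy-19-oxolabda-7,13-dien-15-oic acid (target CNP0312710.1), via C15 mixed acetic anhydride 13 (not isolated)
Conditions: Ac2O (4 equiv), pyridine, DMAP (10 mol %), CH2Cl2, rt; then H2O added, rt, 2 h
Reagents that add atoms: acetic anhydride, CC(=O)OC(C)=O
Why: DMAP-catalysed acylation (nucleophilic catalysis) esterifies the hindered axial C3 alcohol with retention, and the mixed anhydride formed at C15 is cleaved by water at its acetyl carbonyl, returning the free acid and giving the target.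

## Compound list

1 | methyl acetoacetate | CC(=O)CC(=O)OC | starting material
2 | methyl (2E)-3-(p-toluenesulfonyloxy)but-2-enoate (OTs trans to CO2Me) | C/C(OS(=O)(=O)c1ccc(C)cc1)=C\C(=O)OC | intermediate
3 | (−)-andrographolide, (3R,4R,5S,9R,10S,12E,14S)-3,14,19-trihydroxylabda-8(17),12-dien-16,15-olide (ent-labdane; 3-OH equatorial; C19 axial, cis to C20) | O[C@@H]1CC[C@@]2(C)[C@H](C/C=C3/C(=O)OC[C@H]3O)C(=C)CC[C@@H]2[C@]1(C)CO | starting material
4 | (3R,4R,5S,9R,10S)-3,19-dihydroxy-13,14,15,16-tetranorlabd-8(17)-en-12-al | O[C@@H]1CC[C@@]2(C)[C@H](CC=O)C(=C)CC[C@@H]2[C@]1(C)CO | intermediate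
5 | hydrazine monohydrate | NN.O | starting material
6 | (E)-N-unsubstituted hydrazone of 4 at C12 | O[C@@H]1CC[C@@]2(C)[C@H](C/C=N/N)C(=C)CC[C@@H]2[C@]1(C)CO | intermediate
7 | methyl (3R,4R,5S,9R,10S,13E)-3,19-dihydroxylabda-8(17),13-dien-15-oate | O[C@@H]1CC[C@@]2(C)[C@H](CC/C(C)=C/C(=O)OC)C(=C)CC[C@@H]2[C@]1(C)CO | intermediate
8 | methyl (3R,4R,5S,9R,10S,13E)-3,19-dihydroxylabda-7,13-dien-15-oate | O[C@@H]1CC[C@@]2(C)[C@H](CC/C(C)=C/C(=O)OC)C(C)=CC[C@@H]2[C@]1(C)CO | intermediate
9 | methyl (4R,5S,9R,10S,13E)-3,19-dioxolabda-7,13-dien-15-oate | O=C1CC[C@@]2(C)[C@H](CC/C(C)=C/C(=O)OC)C(C)=CC[C@@H]2[C@]1(C)C=O | intermediate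
10 | methyl (3S,4R,5S,9R,10S,13E)-3,19-dihydroxylabda-7,13-dien-15-oate (3-OH axial) | O[C@H]1CC[C@@]2(C)[C@H](CC/C(C)=C/C(=O)OC)C(C)=CC[C@@H]2[C@]1(C)CO | intermediate
11 | (3S,4R,5S,9R,10S,13E)-3,19-dihydroxylabda-7,13-dien-15-oic acid | O[C@H]1CC[C@@]2(C)[C@H](CC/C(C)=C/C(=O)O)C(C)=CC[C@@H]2[C@]1(C)CO | intermediate
12 | (3S,4S,5S,9R,10S,13E)-3-hydroxy-19-oxolabda-7,13-dien-15-oic acid | O[C@H]1CC[C@@]2(C)[C@H](CC/C(C)=C/C(=O)O)C(C)=CC[C@@H]2[C@]1(C)C=O | intermediate
13 | acetic (3S,4S,5S,9R,10S,13E)-3-acetoxy-19-oxolabda-7,13-dien-15-oic anhydride | CC(=O)O[C@H]1CC[C@@]2(C)[C@H](CC/C(C)=C/C(=O)OC(C)=O)C(C)=CC[C@@H]2[C@]1(C)C=O | intermediate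
14 | (3S,4S,5S,9R,10S,13E)-3-acetoxy-19-oxolabda-7,13-dien-15-oic acid | CC(=O)O[C@H]1CC[C@@]2(C)[C@H](CC/C(C)=C/C(=O)O)C(C)=CC[C@@H]2[C@]1(C)C=O | target

## Totals

Total steps: 8. Longest linear sequence: 7 steps (3 to 14, steps 2–8); step 1 is a one-step side branch. C4, C5, C9 and C10 come from andrographolide and are never touched; C3 is set in step 6; the (13E) alkene is set in steps 1 and 3.

## Steps most likely to fail, with fallbacks

**Step 3 (key coupling).** This is the least precedented step. Likely failure modes are: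
- uncatalysed N-vinylation of the hydrazone by the Michael-acceptor tosylate;
- β-hydride elimination from the C12–nickel alkyl;
- C–C bond formation before N2 loss, which would give an allylic diazene and a transposed β,γ-unsaturated ester;
- erosion of E/Z purity.

The fallback sets out from 4 and returns at 7, using a classical acetyl anion equivalent. NaBH4 in MeOH reduces 4 to the C12 alcohol F1. Iodination of the only unhindered primary alcohol (I2, PPh3, imidazole, 0 °C) gives the C12 iodide F2. Alkylation with 2-lithio-2-methyl-1,3-dithiane (3.5 equiv, to cover the two free hydroxyls) gives the dithiane F3. Unmasking with MeI and CaCO3 in aqueous MeCN gives the methyl ketone F4. Horner–Wadsworth–Emmons olefination with trimethyl phosphonoacetate and NaH in warm THF then gives 7, with the minor (13Z) isomer removed by chromatography.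

**Step 2 (cleavage on the unprotected triol).** Risks are competing attack at Δ8(17), over-oxidation of the aldehyde to the acid, and slow alcohol oxidation. The fallback sets out from 3 and returns at 4 by a protect–cleave–release sequence. 2,2-Dimethoxypropane with PPTS gives the 3,19-acetonide F5. KMnO4 in cold THF then cleaves C12=C13 on the protected lactone to the acetonide aldehyde F6. 80% aqueous AcOH at rt releases the diol 4.

**Step 4 (alkene isomerisation).** The risk is regiochemistry (some tetrasubstituted Δ8(9) isomer) or stalling. The fallback sets out from 7 and returns at 8 by a regiospecific oxidation–reductive transposition pair. SeO2 (cat.) with t-BuOOH in CH2Cl2 hydroxylates the ring allylic position to the 7-axial allylic alcohol F7. Mitsunobu displacement of this most reactive (allylic) hydroxyl with 2-nitrobenzenesulfonylhydrazide (PPh3, DEAD, N-methylmorpholine, −30 °C) gives the C7 N-sulfonylhydrazine F8 (not isolated). On warming it loses sulfinic acid to the allylic diazene F9 (not isolated), whose retro-ene loss of N2 delivers H to C17 and places the alkene at C7=C8 (Myers reductive transposition), giving 8.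

## Further compounds

F1 | step 3 | (3R,4R,5S,9R,10S)-13,14,15,16-tetranorlabd-8(17)-ene-3,12,19-triol | O[C@@H]1CC[C@@]2(C)[C@H](CCO)C(=C)CC[C@@H]2[C@]1(C)CO
F2 | step 3 | (3R,4R,5S,9R,10S)-12-iodo-13,14,15,16-tetranorlabd-8(17)-ene-3,19-diol | O[C@@H]1CC[C@@]2(C)[C@H](CCI)C(=C)CC[C@@H]2[C@]1(C)CO
F3 | step 3 | (3R,4R,5S,9R,10S)-13,13-(propane-1,3-diyldithio)-14,15-dinorlabd-8(17)-ene-3,19-diol | O[C@@H]1CC[C@@]2(C)[C@H](CCC3(C)SCCCS3)C(=C)CC[C@@H]2[C@]1(C)CO
F4 | step 3 | (3R,4R,5S,9R,10S)-3,19-dihydroxy-14,15-dinorlabd-8(17)-en-13-one | O[C@@H]1CC[C@@]2(C)[C@H](CCC(C)=O)C(=C)CC[C@@H]2[C@]1(C)CO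
F5 | step 2 | andrographolide 3,19-O-isopropylidene acetal | CC3(C)O[C@@H]1CC[C@@]2(C)[C@H](C/C=C4/C(=O)OC[C@H]4O)C(=C)CC[C@@H]2[C@]1(C)CO3
F6 | step 2 | (3R,4R,5S,9R,10S)-3,19-(isopropylidenedioxy)-13,14,15,16-tetranorlabd-8(17)-en-12-al | CC3(C)O[C@@H]1CC[C@@]2(C)[C@H](CC=O)C(=C)CC[C@@H]2[C@]1(C)CO3
F7 | step 4 | methyl (3R,4R,5S,7S,9S,10S,13E)-3,7,19-trihydroxylabda-8(17),13-dien-15-oate (7-OH axial; C9 geometry unchanged, descriptor changes by priority only) | O[C@@H]1CC[C@@]2(C)[C@H](CC/C(C)=C/C(=O)OC)C(=C)[C@@H](O)C[C@@H]2[C@]1(C)CO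
F8 | step 4 | methyl (3R,4R,5S,7R,9S,10S,13E)-7-[1-(2-nitrophenylsulfonyl)hydrazinyl]-3,19-dihydroxylabda-8(17),13-dien-15-oate | O[C@@H]1CC[C@@]2(C)[C@H](CC/C(C)=C/C(=O)OC)C(=C)[C@H](N(N)S(=O)(=O)c3ccccc3[N+](=O)[O-])C[C@@H]2[C@]1(C)CO
F9 | step 4 | methyl (3R,4R,5S,7R,9S,10S,13E)-7-diazenyl-3,19-dihydroxylabda-8(17),13-dien-15-oate | O[C@@H]1CC[C@@]2(C)[C@H](CC/C(C)=C/C(=O)OC)C(=C)[C@H](N=N)C[C@@H]2[C@]1(C)CO
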